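**Plan**
- Retrosynthetic cuts: (a) the two O-benzyl groups; (b) the quinone ring at C4–C4a and C1–C8a, giving aryl bromide 10 and methyl semisquarate 13, a C4 unit that already carries C1=O, C2–OMe, C3–H and C4=O; (c) the ArCH2–C6 bond (Negishi) and the aryl–C8 bond (Suzuki), back to 3-iodo-2-methylaniline 1.
- Forward: all three benzene rings are bought. The central one is dressed in the order Br (later C8a), aryl (C8), I in place of NH2, benzyl (C6). The C4 unit is then attached at C8a, and the quinone ring, the only ring made, closes last by thermal ring expansion of a 4-aryl-4-hydroxycyclobutenone.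
- Enabling feature: in the benzenoid ring, C8a lies between the aryl-bearing C8 and C4a–H, so the aryl group on the cyclobutenone has a single free ortho carbon for the 6π closure. The C2–OMe/C1=O adjacency follows from which carbonyl of 13 the aryllithium attacks.
- Stereochemistry: the target has no stereocentre, so nothing has to be set.

Key step: step 8

Remark: larreantin as drawn is achiral (no stereocentre; the C8 aryl ring has two ortho hydrogens and rotates freely), so the "single enantiomer" requirement is met without stereocontrol; the racemic carbinol centres of 12 and 15 disappear on the way.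

**Route**

Step 1
Reactants: 1 3-iodo-2-methylaniline
Product: 2 4-bromo-3-iodo-2-methylaniline
Conditions: NBS (1.0 equiv), MeCN, 0 °C
Reagents that add atoms: N-bromosuccinimide, O=C1CCC(=O)N1Br
Why: Electrophilic aromatic bromination of an aniline with NBS should go para to the amino group, the strongest director, which is the carbon next to iodine (the later C8a), and one equivalent at 0 °C should stop at the monobromide.

Step 2
Reactants: 2 4-bromo-3-iodo-2-methylaniline; 3 [4-(benzyloxy)-3-methoxyphenyl]boronic acid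
Product: 4 4'-(benzyloxy)-6-bromo-3'-methoxy-2-methyl-[1,1'-biphenyl]-3-amine
Conditions: Pd(PPh3)4 (cat.), Na2CO3, DME–H2O, 85 °C
Reagents that add atoms: none
Why: Suzuki–Miyaura coupling, in which oxidative addition of Pd(0) into C–I is much faster than into C–Br (further deactivated by the para amino group), so the guaiacyl ring should go only to the carbon between methyl and bromine, with the free aniline tolerated.

Step 3
Reactants: 4 4'-(benzyloxy)-6-bromo-3'-methoxy-2-methyl-[1,1'-biphenyl]-3-amine
Product: 6 4'-(benzyloxy)-6-bromo-3-iodo-3'-methoxy-2-methyl-1,1'-biphenyl, via arenediazonium chloride 5 (not isolated)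
Conditions: NaNO2, aq. HCl, MeCN, 0 °C; then KI, 0 °C to rt
Reagents that add atoms: potassium iodide, [K+].[I-]
Why: Diazotisation and iodo-dediazoniation (Sandmeyer-type) exchange NH2 for I at the carbon ortho to methyl; the diazonium group is meta to the biaryl bond and cannot reach the electron-rich ring intramolecularly, and the benzyl ether and aryl bromide are inert.

Step 4
Reactants: 7 [4-(benzyloxy)-3-methoxyphenyl]methanol
Product: 8 1-(benzyloxy)-4-(chloromethyl)-2-methoxybenzene
Conditions: SOCl2, cat. DMF, CH2Cl2, 0 °C to rt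
Reagents that add atoms: thionyl chloride, O=S(Cl)Cl
Why: Chlorination of an electron-rich benzylic alcohol with thionyl chloride (via the chlorosulfite) is a standard substitution, and the benzyl aryl ether should survive the brief exposure to HCl.

Step 5
Reactants: 8 1-(benzyloxy)-4-(chloromethyl)-2-methoxybenzene; 6 4'-(benzyloxy)-6-bromo-3-iodo-3'-methoxy-2-methyl-1,1'-biphenyl
Product: 10 4'-(benzyloxy)-3-[4-(benzyloxy)-3-methoxybenzyl]-6-bromo-3'-methoxy-2-methyl-1,1'-biphenyl, via benzylzinc chloride 9 (not isolated)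
Conditions: 8, Zn dust, LiCl, THF, 25 °C; then 6, Pd(PPh3)4 (cat.), THF, 25–40 °C
Reagents that add atoms: none
Why: Negishi sp3–sp2 coupling, in which LiCl-promoted zinc insertion into the benzylic C–Cl bond gives 9, which transmetalates to the arylpalladium iodide formed selectively at C–I under mild conditions, leaving the more hindered C–Br bond for step 7.

Step 6
Reactants: 11 3,4-dimethoxycyclobut-3-ene-1,2-dione (dimethyl squarate)
Product: 13 3-methoxycyclobut-3-ene-1,2-dione (methyl semisquarate), via hydride adduct 12 (not isolated)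
Conditions: LiAlH(Ot-Bu)3, THF, −78 to −20 °C; then conc. HCl, CH2Cl2, 0 °C to rt
Reagents that add atoms: none
Why: Hydride 1,2-addition to one squarate carbonyl, then acid-induced ionisation of the carbinol, capture of the methoxy-stabilised cation by water and loss of methanol (the established reduction–elimination route from dialkyl squarates to alkyl semisquarates) should give the C4 unit with H at the later C3.

Step 7
Reactants: 10 4'-(benzyloxy)-3-[4-(benzyloxy)-3-methoxybenzyl]-6-bromo-3'-methoxy-2-methyl-1,1'-biphenyl; 13 3-methoxycyclobut-3-ene-1,2-dione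
Product: 15 4-{4'-(benzyloxy)-5-[4-(benzyloxy)-3-methoxybenzyl]-3'-methoxy-6-methylbiphenyl-2-yl}-4-hydroxy-3-methoxycyclobut-2-en-1-one (racemic), via aryllithium 14 (not isolated)
Conditions: t-BuLi (2 equiv), THF, −78 °C; cannulate into 13, THF, −78 °C; aq. NH4Cl
Reagents that add atoms: none
Why: Bromine–lithium exchange gives 2-biaryllithium 14, which should add 1,2 to the ketone-like carbonyl of 13 (the one flanked by C–OMe; the other is a vinylogous ester), as is known for organolithium additions to 3-alkoxycyclobutenediones, so the carbinol carbon ends up next to the methoxy-bearing carbon.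

Step 8
Reactants: 15 4-{4'-(benzyloxy)-5-[4-(benzyloxy)-3-methoxybenzyl]-3'-methoxy-6-methylbiphenyl-2-yl}-4-hydroxy-3-methoxycyclobut-2-en-1-one
Product: 18 8-[4-(benzyloxy)-3-methoxyphenyl]-6-[4-(benzyloxy)-3-methoxybenzyl]-2-methoxy-7-methylnaphthalene-1,4-dione, via dienylketene 16 (not isolated), via benzylated hydroquinone 17 (not isolated)
Conditions: p-xylene, 138 °C, Ar; then Ag2O, K2CO3, rt
Reagents that add atoms: none
Why: Thermal ring expansion of a 4-aryl-4-hydroxycyclobutenone (Moore rearrangement): conrotatory 4π-electrocyclic opening of the C1–C4 bond of the cyclobutenone gives dienylketene 16, whose ketene carbon closes onto the free ortho carbon of the aryl ring by a thermal 6π-electrocyclisation (the new bond is the later C4–C4a), and tautomerisation gives hydroquinone 17, which Ag2O dehydrogenates to the quinone. The closest known reaction type is the thermolysis of 4-aryl-4-hydroxycyclobutenones to 1,4-naphthoquinones. The six-membered quinone ring is closed by a pericyclic 6π (disrotatory) closure, not a polar cyclisation, so no activating group is needed. No stereocentre is formed and the racemic carbinol centre of 15 is destroyed. The step needs (i) outward rotation of the donor OH so that the aryl group sits cis to the ketene, which the 4-hydroxy group itself imposes (torquoselectivity), (ii) closure at one site only, secured because the other ortho carbon (later C8) carries the guaiacyl ring, and (iii) OMe at C2 next to C1=O, already fixed in 15 by the connectivity C(OH)Ar–C(OMe)=CH–C=O.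

Step 9
Reactants: 18 8-[4-(benzyloxy)-3-methoxyphenyl]-6-[4-(benzyloxy)-3-methoxybenzyl]-2-methoxy-7-methylnaphthalene-1,4-dione
Product: 20 larreantin, via free hydroquinone 19 (not isolated)
Conditions: H2 (1 atm), 10% Pd/C, EtOAc–MeOH, rt; filter; air, rt
Reagents that add atoms: none
Why: Hydrogenolysis of the two benzyl aryl ethers over Pd/C also reduces the quinone reversibly to hydroquinone 19, which air should re-oxidise to the quinone on work-up, while the biaryl, the diarylmethane and the methyl ethers are inert.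

**Compound list**

1 | 3-iodo-2-methylaniline | Cc1c(N)cccc1I | starting material
2 | 4-bromo-3-iodo-2-methylaniline | Cc1c(N)ccc(Br)c1I | intermediate
3 | [4-(benzyloxy)-3-methoxyphenyl]boronic acid | COc1cc(B(O)O)ccc1OCc1ccccc1 | starting material
4 | 4'-(benzyloxy)-6-bromo-3'-methoxy-2-methyl-[1,1'-biphenyl]-3-amine | Cc1c(N)ccc(Br)c1-c1ccc(OCc2ccccc2)c(OC)c1 | intermediate
5 | 4'-(benzyloxy)-6-bromo-3'-methoxy-2-methylbiphenyl-3-diazonium chloride (not isolated) | Cc1c([N+]#N)ccc(Br)c1-c1ccc(OCc2ccccc2)c(OC)c1.[Cl-] | intermediate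
6 | 4'-(benzyloxy)-6-bromo-3-iodo-3'-methoxy-2-methyl-1,1'-biphenyl | Cc1c(I)ccc(Br)c1-c1ccc(OCc2ccccc2)c(OC)c1 | intermediate
7 | [4-(benzyloxy)-3-methoxyphenyl]methanol | COc1cc(CO)ccc1OCc1ccccc1 | starting material
8 | 1-(benzyloxy)-4-(chloromethyl)-2-methoxybenzene | COc1cc(CCl)ccc1OCc1ccccc1 | intermediate
9 | [4-(benzyloxy)-3-methoxybenzyl]zinc chloride (not isolated) | COc1cc(C[Zn]Cl)ccc1OCc1ccccc1 | intermediate
10 | 4'-(benzyloxy)-3-[4-(benzyloxy)-3-methoxybenzyl]-6-bromo-3'-methoxy-2-methyl-1,1'-biphenyl | Cc1c(Cc2ccc(OCc3ccccc3)c(OC)c2)ccc(Br)c1-c1ccc(OCc2ccccc2)c(OC)c1 | intermediate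
11 | 3,4-dimethoxycyclobut-3-ene-1,2-dione (dimethyl squarate) | COC1=C(OC)C(=O)C1=O | starting material
12 | 4-hydroxy-2,3-dimethoxycyclobut-2-en-1-one (racemic, not isolated) | COC1=C(OC)C(O)C1=O | intermediate
13 | 3-methoxycyclobut-3-ene-1,2-dione (methyl semisquarate) | COC1=CC(=O)C1=O | intermediate
14 | {4'-(benzyloxy)-5-[4-(benzyloxy)-3-methoxybenzyl]-3'-methoxy-6-methylbiphenyl-2-yl}lithium (not isolated) | [Li]c1ccc(Cc2ccc(OCc3ccccc3)c(OC)c2)c(C)c1-c1ccc(OCc2ccccc2)c(OC)c1 | intermediate
15 | 4-{4'-(benzyloxy)-5-[4-(benzyloxy)-3-methoxybenzyl]-3'-methoxy-6-methylbiphenyl-2-yl}-4-hydroxy-3-methoxycyclobut-2-en-1-one (racemic) | O=C1C=C(OC)C1(O)c1ccc(Cc2ccc(OCc3ccccc3)c(OC)c2)c(C)c1-c1ccc(OCc2ccccc2)c(OC)c1 | intermediate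
16 | (3Z)-4-{4'-(benzyloxy)-5-[4-(benzyloxy)-3-methoxybenzyl]-3'-methoxy-6-methylbiphenyl-2-yl}-4-hydroxy-3-methoxybuta-1,3-dien-1-one (aryl cis to the ketene; not isolated) | O=C=C/C(OC)=C(\c1ccc(Cc2ccc(OCc3ccccc3)c(OC)c2)c(C)c1-c1ccc(OCc2ccccc2)c(OC)c1)O | intermediate
17 | 8-[4-(benzyloxy)-3-methoxyphenyl]-6-[4-(benzyloxy)-3-methoxybenzyl]-2-methoxy-7-methylnaphthalene-1,4-diol (not isolated) | COc1cc(O)c2cc(Cc3ccc(OCc4ccccc4)c(OC)c3)c(C)c(-c3ccc(OCc4ccccc4)c(OC)c3)c2c1O | intermediate
18 | 8-[4-(benzyloxy)-3-methoxyphenyl]-6-[4-(benzyloxy)-3-methoxybenzyl]-2-methoxy-7-methylnaphthalene-1,4-dione | COC1=CC(=O)c2cc(Cc3ccc(OCc4ccccc4)c(OC)c3)c(C)c(-c3ccc(OCc4ccccc4)c(OC)c3)c2C1=O | intermediate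
19 | 8-(4-hydroxy-3-methoxyphenyl)-6-(4-hydroxy-3-methoxybenzyl)-2-methoxy-7-methylnaphthalene-1,4-diol (not isolated) | COc1cc(O)c2cc(Cc3ccc(O)c(OC)c3)c(C)c(-c3ccc(O)c(OC)c3)c2c1O | intermediate
20 | larreantin, 8-(4-hydroxy-3-methoxyphenyl)-6-(4-hydroxy-3-methoxybenzyl)-2-methoxy-7-methylnaphthalene-1,4-dione | COC1=CC(=O)c2cc(Cc3ccc(O)c(OC)c3)c(C)c(-c3ccc(O)c(OC)c3)c2C1=O | target

**Step count and risks**

Total step count: 9. Longest linear sequence: 7 steps (steps 1, 2, 3, 5, 7, 8, 9, from 1 to 20); steps 4 and 6 are side branches.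

Steps most likely to fail:

1. Step 7. The hindered 2-biaryllithium may attack the vinylogous-ester carbonyl, or displace methoxide by conjugate addition–elimination. The small, labile methyl semisquarate may also be lost to proton transfer or self-condensation. The fallback sets out from 10 and returns at 18; it swaps the C4 block for the bulkier, isolable isopropyl ester and brings in the methyl ether afterwards. Commercial diisopropyl squarate would be reduced with LiAlH(Ot-Bu)3 to 4-hydroxy-2,3-diisopropoxycyclobut-2-en-1-one F1 (not isolated), which HCl should convert into 3-isopropoxycyclobut-3-ene-1,2-dione F2. Aryllithium 14, made from 10 as in step 7, would be added to F2 to give 4-aryl-4-hydroxy-3-isopropoxycyclobut-2-en-1-one F3, in which the larger alkoxy group shields the vinylogous-ester carbonyl and the alkoxy-bearing carbon. Thermolysis and silver(I) oxide oxidation as in step 8 should lead through the isopropoxy dienylketene F4 and the isopropoxy hydroquinone F5 to 2-isopropoxynaphthoquinone F6. Acid-catalysed vinylogous transesterification (cat. p-TsOH, MeOH, 60 °C) should then exchange the alkoxy group at C2 and give 18.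

2. Step 8. The 6π closure onto the crowded biaryl ring may be slow, so the dienylketene could be diverted into lactonisation by its own hydroxyl group (butenolide formation) or into oligomers, and the free hydroquinone could be over-oxidised. The fallback sets out from 15 and returns at 17; it closes a ketene that has no free hydroxyl and delivers the ring as a mono-protected hydroquinone. Silylation (TMSCl, Et3N, CH2Cl2) should give 4-aryl-3-methoxy-4-(trimethylsilyloxy)cyclobut-2-en-1-one F7. Heating in p-xylene should open it to the silyloxy dienylketene F8 (not isolated), which can only undergo electrocyclisation, giving 5-aryl-7-benzyl-3-methoxy-6-methyl-4-(trimethylsilyloxy)naphthalen-1-ol F9. K2CO3 in methanol under air should remove the silyl group to give 17, which is oxidised to 18 by air or as in step 8.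

3. Step 2. Transmetalation and reductive elimination at the C–I bond flanked by methyl and bromine may be slow, which would allow protodeiodination or loss of the I/Br discrimination (double coupling). The fallback sets out from 1 and returns at 4; it inverts the order of coupling and halogenation. Suzuki–Miyaura coupling of 1 with 3 (one halogen, one ortho substituent) should give 4'-(benzyloxy)-3'-methoxy-2-methyl-[1,1'-biphenyl]-3-amine F10. NBS in MeCN at 0 °C should then brominate para to the amino group, at the carbon next to the biaryl bond, because the aniline ring is far more nucleophilic than the dialkoxybenzene ring; this gives 4.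

**Further compounds**

F1 | step 7 | 4-hydroxy-2,3-diisopropoxycyclobut-2-en-1-one (racemic, not isolated) | CC(C)OC1=C(OC(C)C)C(O)C1=O
F2 | step 7 | 3-isopropoxycyclobut-3-ene-1,2-dione | CC(C)OC1=CC(=O)C1=O
F3 | step 7 | 4-{4'-(benzyloxy)-5-[4-(benzyloxy)-3-methoxybenzyl]-3'-methoxy-6-methylbiphenyl-2-yl}-4-hydroxy-3-isopropoxycyclobut-2-en-1-one (racemic) | O=C1C=C(OC(C)C)C1(O)c1ccc(Cc2ccc(OCc3ccccc3)c(OC)c2)c(C)c1-c1ccc(OCc2ccccc2)c(OC)c1
F4 | step 7 | (3Z)-4-aryl-4-hydroxy-3-isopropoxybuta-1,3-dien-1-one, isopropoxy analogue of 16 (not isolated) | O=C=C/C(OC(C)C)=C(\c1ccc(Cc2ccc(OCc3ccccc3)c(OC)c2)c(C)c1-c1ccc(OCc2ccccc2)c(OC)c1)O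
F5 | step 7 | 8-[4-(benzyloxy)-3-methoxyphenyl]-6-[4-(benzyloxy)-3-methoxybenzyl]-2-isopropoxy-7-methylnaphthalene-1,4-diol (not isolated) | CC(C)Oc1cc(O)c2cc(Cc3ccc(OCc4ccccc4)c(OC)c3)c(C)c(-c3ccc(OCc4ccccc4)c(OC)c3)c2c1O
F6 | step 7 | 8-[4-(benzyloxy)-3-methoxyphenyl]-6-[4-(benzyloxy)-3-methoxybenzyl]-2-isopropoxy-7-methylnaphthalene-1,4-dione | CC(C)OC1=CC(=O)c2cc(Cc3ccc(OCc4ccccc4)c(OC)c3)c(C)c(-c3ccc(OCc4ccccc4)c(OC)c3)c2C1=O
F7 | step 8 | 4-{4'-(benzyloxy)-5-[4-(benzyloxy)-3-methoxybenzyl]-3'-methoxy-6-methylbiphenyl-2-yl}-3-methoxy-4-(trimethylsilyloxy)cyclobut-2-en-1-one (racemic) | O=C1C=C(OC)C1(O[Si](C)(C)C)c1ccc(Cc2ccc(OCc3ccccc3)c(OC)c2)c(C)c1-c1ccc(OCc2ccccc2)c(OC)c1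
F8 | step 8 | (3Z)-4-aryl-3-methoxy-4-(trimethylsilyloxy)buta-1,3-dien-1-one, silyl ether of 16 (not isolated) | O=C=C/C(OC)=C(\c1ccc(Cc2ccc(OCc3ccccc3)c(OC)c2)c(C)c1-c1ccc(OCc2ccccc2)c(OC)c1)O[Si](C)(C)C
F9 | step 8 | 5-[4-(benzyloxy)-3-methoxyphenyl]-7-[4-(benzyloxy)-3-methoxybenzyl]-3-methoxy-6-methyl-4-(trimethylsilyloxy)naphthalen-1-ol | COc1cc(O)c2cc(Cc3ccc(OCc4ccccc4)c(OC)c3)c(C)c(-c3ccc(OCc4ccccc4)c(OC)c3)c2c1O[Si](C)(C)C
F10 | step 2 | 4'-(benzyloxy)-3'-methoxy-2-methyl-[1,1'-biphenyl]-3-amine | Cc1c(N)cccc1-c1ccc(OCc2ccccc2)c(OC)c1
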